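**Strategy.** Everything rests on cutting the ring-fusion bond C3a–C6a of the cyclopentane ring (C3a, C4, C5, C6, C6a) of the cis-fused cyclopenta[c]isoxazolidine. The feature exploited is that C6a carries N1 while its neighbour C3a carries C3, a carbon outside the carbocycle. This is the pattern left when the amino-bearing α-carbon of a cyclohexanone migrates to the other α-carbon and the carbonyl carbon is pushed out of the ring. One photochemical Wolff rearrangement thus forms C3a–C6a, the five-membered carbocycle and the C3a stereocentre, with C6a transferred intact. Its precursor is the enantiopure N-Boc 2-amino-6-diazocyclohexanone; the two chains, N1–O2, O2–C3 and the C3 stereocentre follow.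

Key step: step 4

Remark: the amino alcohol is used as its free base, and the hemiketal carbon C3 of the penultimate compound is carried as a mixture of both configurations, which is of no consequence because C3 becomes trigonal in the last step.

**Route**

Step 1
Reactants: 1 (1R,2R)-2-aminocyclohexan-1-ol
Product: 2 tert-butyl N-[(1R,2R)-2-hydroxycyclohexyl]carbamate
Conditions: Boc2O, CH2Cl2, 0 °C to rt
Reagents that add atoms: di-tert-butyl dicarbonate, CC(C)(C)OC(=O)OC(=O)OC(C)(C)C
Why: Chemoselective N-acylation (carbamate formation) of the amine beside the less nucleophilic secondary alcohol, with no stereocentre involved.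

Step 2
Reactants: 2 tert-butyl N-[(1R,2R)-2-hydroxycyclohexyl]carbamate
Product: 3 tert-butyl N-[(1R)-2-oxocyclohexyl]carbamate
Conditions: Dess–Martin periodinane, CH2Cl2, 0 °C to rt
Reagents that add atoms: none
Why: Dess–Martin oxidation of a secondary alcohol under near-neutral conditions, which should leave the epimerisable nitrogen-bearing α-carbon untouched.

Step 3
Reactants: 3 tert-butyl N-[(1R)-2-oxocyclohexyl]carbamate
Product: 5 tert-butyl N-[(1R)-3-diazo-2-oxocyclohexyl]carbamate, via trifluoroacetyl ketone 4 (not isolated)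
Conditions: LiN(SiMe3)2 (2.2 equiv), THF, −78 °C; CF3CO2CH2CF3; 5% aq. HCl work-up; then MsN3, Et3N, H2O (1 equiv), MeCN, rt
Reagents that add atoms: methanesulfonyl azide, CS(=O)(=O)N=[N+]=[N-]
Why: Detrifluoroacetylative (Danheiser) diazo transfer, in which the first equivalent of base turns the carbamate N–H into an N-anion that blocks enolisation towards C1, so that the kinetic enolate, the Claisen-type trifluoroacetylation and the diazo transfer all occur at the methylene α-carbon and C1 keeps its configuration.

Step 4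
Reactants: 5 tert-butyl N-[(1R)-3-diazo-2-oxocyclohexyl]carbamate
Product: 7 methyl (1S,2R)-2-[(tert-butoxycarbonyl)amino]cyclopentane-1-carboxylate, via ketene 6 (not isolated)
Conditions: hν (350 nm, Pyrex), MeOH, 0 °C
Reagents that add atoms: methanol, CO
Why: Excitation of the diazoketone, whose ring holds C=O and C=N2 s-cis, expels N2 and, in concert or through a short-lived singlet acyl carbene, shifts the C1–C2 bond so that the nitrogen-bearing carbon C1 bonds to the former diazo carbon and the carbonyl carbon leaves the ring as ketene 6, which adds methanol and tautomerises to ester 7. The closest known reaction type is the photochemical Wolff ring contraction of 2-diazocyclohexanones to cyclopentanecarboxylic esters. The cyclopentane ring (future C3a, C4, C5, C6, C6a) is closed not by a cyclisation but by this 1,2-carbon shift, a ring contraction that makes the C3a–C6a bond. C6a is not newly created and should keep its R configuration because the migrating carbon moves with retention, while the new stereocentre C3a is set by kinetic protonation of the exocyclic ester enol on the face anti to the neighbouring carbamate, which leaves ester and nitrogen cis. The step needs rearrangement to win over O–H insertion into methanol and 1,2-hydride shift to an enone; C1 is the only carbon on the carbonyl that can migrate, the locked s-cis geometry favours the concerted pathway, and direct irradiation without a metal avoids carbenoid chemistry.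

Step 5
Reactants: 7 methyl (1S,2R)-2-[(tert-butoxycarbonyl)amino]cyclopentane-1-carboxylate
Product: 8 tert-butyl N-[(1R,2S)-2-[methoxy(methyl)carbamoyl]cyclopentyl]carbamate
Conditions: MeNHOMe·HCl, i-PrMgCl, THF, −20 to 0 °C
Reagents that add atoms: N,O-dimethylhydroxylamine hydrochloride, CNOC.Cl
Why: Weinreb amide formation by aminolysis of the methyl ester with the chloromagnesium amide of N,O-dimethylhydroxylamine at low temperature, where the magnesiated carbamate shields the neighbouring centres from epimerisation.

Step 6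
Reactants: 9 3-methylpyridine; 10 1,7-dibromoheptane
Product: 12 3-(8-bromooctyl)pyridine, via 3-picolyllithium 11 (not isolated)
Conditions: LiN(i-Pr)2, THF, −78 °C; then 10 (4 equiv), −78 to −20 °C
Reagents that add atoms: none
Why: Lateral lithiation of 3-picoline and SN2 alkylation, with the large excess of dibromide suppressing double substitution; the bromide is kept cold and dilute and divided at once between steps 7 and 8, so that it does not quaternise its own pyridine nitrogen.

Step 7
Reactants: 8 tert-butyl N-[(1R,2S)-2-[methoxy(methyl)carbamoyl]cyclopentyl]carbamate; 12 3-(8-bromooctyl)pyridine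
Product: 14 tert-butyl N-[(1R,2S)-2-[9-(pyridin-3-yl)nonanoyl]cyclopentyl]carbamate, via Grignard reagent 13 (not isolated)
Conditions: 12, Mg, THF, rt to 40 °C; 8, i-PrMgCl (1.0 equiv), THF, −20 °C; then 13 (1.6 equiv), 0 °C to rt; aq. NH4Cl
Reagents that add atoms: none
Why: Weinreb ketone synthesis, in which the N-methoxy chelate of the tetrahedral adduct prevents over-addition, prior N-deprotonation with i-PrMgCl spares the pyridyl Grignard reagent, and unactivated pyridine rings do not add alkylmagnesium halides at these temperatures.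

Step 8
Reactants: 12 3-(8-bromooctyl)pyridine; 15 2-(4-bromobutyl)-1,3-dioxolane
Product: 17 3-[12-(1,3-dioxolan-2-yl)dodecyl]pyridine, via acetal Grignard reagent 16 (not isolated)
Conditions: 15, Mg, THF, rt; then 16 (1.5 equiv) added to 12, Li2CuCl4 (3 mol%), THF, −10 to 0 °C; aq. NH4Cl
Reagents that add atoms: none
Why: Copper-catalysed (Kochi-type) sp3–sp3 cross-coupling of a primary alkylmagnesium bromide with a primary alkyl bromide, in which the dioxolane is inert to the Grignard reagent, an unactivated pyridine ring does not add alkylmagnesium halides at or below 0 °C, and the second portion of 12 serves as the electrophile so that it needs no metalation.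

Step 9
Reactants: 17 3-[12-(1,3-dioxolan-2-yl)dodecyl]pyridine
Product: 18 13-(pyridin-3-yl)tridecanal
Conditions: 2 M aq. HCl, THF, rt; then NaHCO3
Reagents that add atoms: water, O
Why: Acid-catalysed hydrolysis of the 1,3-dioxolane (acetal cleavage) in a large excess of water frees the aldehyde, the pyridine being only protonated and released again on neutralisation, and the aldehyde is taken into step 10 without storage.

Step 10
Reactants: 14 tert-butyl N-[(1R,2S)-2-[9-(pyridin-3-yl)nonanoyl]cyclopentyl]carbamate; 18 13-(pyridin-3-yl)tridecanal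
Product: 20 1-[(1S,2R)-2-{[13-(pyridin-3-yl)tridecyl]amino}cyclopentyl]-9-(pyridin-3-yl)nonan-1-one, via amino ketone 19 (not isolated)
Conditions: TFA, CH2Cl2, 0 °C; evaporate; then 18 (1.05 equiv), Et3N, NaBH(OAc)3, ClCH2CH2Cl, rt
Reagents that add atoms: none
Why: Acidolytic Boc cleavage followed by reductive amination with NaBH(OAc)3, which mono-alkylates the α-branched primary amine, does not reduce the ketone, and avoids an alkyl halide that would also quaternise the pyridine nitrogens.

Step 11
Reactants: 20 1-[(1S,2R)-2-{[13-(pyridin-3-yl)tridecyl]amino}cyclopentyl]-9-(pyridin-3-yl)nonan-1-one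
Product: 21 O-benzoyl-N-{(1R,2S)-2-[9-(pyridin-3-yl)nonanoyl]cyclopentyl}-N-[13-(pyridin-3-yl)tridecyl]hydroxylamine
Conditions: (BzO)2 (1.1 equiv), K2HPO4, DMF, rt
Reagents that add atoms: dibenzoyl peroxide, O=C(OOC(=O)c1ccccc1)c1ccccc1
Why: Electrophilic N-oxidation of a secondary amine by attack on the peroxide O–O bond under phosphate buffering (which suppresses N-benzoylation) installs N1–O2, while the far less nucleophilic pyridine nitrogens should not react.

Step 12
Reactants: 21 O-benzoyl-N-{(1R,2S)-2-[9-(pyridin-3-yl)nonanoyl]cyclopentyl}-N-[13-(pyridin-3-yl)tridecyl]hydroxylamine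
Product: 23 (3aS,6aR)-3-[8-(pyridin-3-yl)octyl]-1-[13-(pyridin-3-yl)tridecyl]hexahydro-1H-cyclopenta[c][1,2]oxazol-3-ol, via N-hydroxy amino ketone 22 (not isolated)
Conditions: K2CO3 (0.2 equiv), MeOH, 0 °C to rt
Reagents that add atoms: none
Why: Transesterification to methyl benzoate frees the N-hydroxy group, which adds to the 1,3-related ketone in a 5-exo-trig closure (ring–chain tautomerism of β-hydroxyamino ketones) to form O2–C3 and the cis-fused hemiketal, the only fusion the bicycle can readily adopt.

Step 13
Reactants: 23 (3aS,6aR)-3-[8-(pyridin-3-yl)octyl]-1-[13-(pyridin-3-yl)tridecyl]hexahydro-1H-cyclopenta[c][1,2]oxazol-3-ol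
Product: 25 pyrinodemin B = (3S,3aS,6aR)-3-[8-(pyridin-3-yl)octyl]-1-[13-(pyridin-3-yl)tridecyl]hexahydro-1H-cyclopenta[c][1,2]oxazole, via oxocarbenium ion 24 (not isolated)
Conditions: Et3SiH (10 equiv), BF3·OEt2 (6 equiv), CH2Cl2, −40 to 0 °C
Reagents that add atoms: none
Why: Ionic hydrogenation of a cyclic hemiketal (lactol-type reduction), in which BF3 in excess over the two pyridines ionises C3–OH to the O2-stabilised oxocarbenium ion and the silane delivers hydride to C3 from the convex face of the cis-bicyclo[3.3.0] skeleton, syn to H-3a, so that the octyl chain ends on the concave face and C3 is S.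

**Compound list**

1 | (1R,2R)-2-aminocyclohexan-1-ol | N[C@@H]1CCCC[C@H]1O | starting material
2 | tert-butyl N-[(1R,2R)-2-hydroxycyclohexyl]carbamate | CC(C)(C)OC(=O)N[C@@H]1CCCC[C@H]1O | intermediate
3 | tert-butyl N-[(1R)-2-oxocyclohexyl]carbamate | CC(C)(C)OC(=O)N[C@@H]1CCCCC1=O | intermediate
4 | tert-butyl N-[(1R)-2-oxo-3-(2,2,2-trifluoroacetyl)cyclohexyl]carbamate (C3 epimers and enol form) | CC(C)(C)OC(=O)N[C@@H]1CCCC(C(=O)C(F)(F)F)C1=O | intermediate
5 | tert-butyl N-[(1R)-3-diazo-2-oxocyclohexyl]carbamate | CC(C)(C)OC(=O)N[C@@H]1CCCC(=[N+]=[N-])C1=O | intermediate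
6 | tert-butyl N-[(1R)-2-(oxomethylidene)cyclopentyl]carbamate (ketene) | CC(C)(C)OC(=O)N[C@@H]1CCCC1=C=O | intermediate
7 | methyl (1S,2R)-2-[(tert-butoxycarbonyl)amino]cyclopentane-1-carboxylate | COC(=O)[C@H]1CCC[C@H]1NC(=O)OC(C)(C)C | intermediate
8 | tert-butyl N-[(1R,2S)-2-[methoxy(methyl)carbamoyl]cyclopentyl]carbamate | CON(C)C(=O)[C@H]1CCC[C@H]1NC(=O)OC(C)(C)C | intermediate
9 | 3-methylpyridine | Cc1cccnc1 | starting material
10 | 1,7-dibromoheptane | BrCCCCCCCBr | starting material
11 | 3-picolyllithium, (pyridin-3-ylmethyl)lithium | [Li]Cc1cccnc1 | intermediate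
12 | 3-(8-bromooctyl)pyridine | BrCCCCCCCCc1cccnc1 | intermediate
13 | [8-(pyridin-3-yl)octyl]magnesium bromide | Br[Mg]CCCCCCCCc1cccnc1 | intermediate
14 | tert-butyl N-[(1R,2S)-2-[9-(pyridin-3-yl)nonanoyl]cyclopentyl]carbamate | O=C(CCCCCCCCc1cccnc1)[C@H]1CCC[C@H]1NC(=O)OC(C)(C)C | intermediate
15 | 2-(4-bromobutyl)-1,3-dioxolane | BrCCCCC1OCCO1 | starting material
16 | [4-(1,3-dioxolan-2-yl)butyl]magnesium bromide | Br[Mg]CCCCC1OCCO1 | intermediate
17 | 3-[12-(1,3-dioxolan-2-yl)dodecyl]pyridine | O1CCOC1CCCCCCCCCCCCc1cccnc1 | intermediate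
18 | 13-(pyridin-3-yl)tridecanal | O=CCCCCCCCCCCCCc1cccnc1 | intermediate
19 | 1-[(1S,2R)-2-aminocyclopentyl]-9-(pyridin-3-yl)nonan-1-one | O=C(CCCCCCCCc1cccnc1)[C@H]1CCC[C@H]1N | intermediate
20 | 1-[(1S,2R)-2-{[13-(pyridin-3-yl)tridecyl]amino}cyclopentyl]-9-(pyridin-3-yl)nonan-1-one | O=C(CCCCCCCCc1cccnc1)[C@H]1CCC[C@H]1NCCCCCCCCCCCCCc1cccnc1 | intermediate
21 | O-benzoyl-N-{(1R,2S)-2-[9-(pyridin-3-yl)nonanoyl]cyclopentyl}-N-[13-(pyridin-3-yl)tridecyl]hydroxylamine | O=C(CCCCCCCCc1cccnc1)[C@H]1CCC[C@H]1N(OC(=O)c1ccccc1)CCCCCCCCCCCCCc1cccnc1 | intermediate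
22 | 1-[(1S,2R)-2-{hydroxy[13-(pyridin-3-yl)tridecyl]amino}cyclopentyl]-9-(pyridin-3-yl)nonan-1-one | O=C(CCCCCCCCc1cccnc1)[C@H]1CCC[C@H]1N(O)CCCCCCCCCCCCCc1cccnc1 | intermediate
23 | (3aS,6aR)-3-[8-(pyridin-3-yl)octyl]-1-[13-(pyridin-3-yl)tridecyl]hexahydro-1H-cyclopenta[c][1,2]oxazol-3-ol (both C3 configurations) | c1cncc(CCCCCCCCCCCCCN2OC(O)(CCCCCCCCc3cccnc3)[C@H]3CCC[C@H]32)c1 | intermediate
24 | (3aS,6aR)-3-[8-(pyridin-3-yl)octyl]-1-[13-(pyridin-3-yl)tridecyl]-1,3a,4,5,6,6a-hexahydrocyclopenta[c][1,2]oxazol-2-ium (oxocarbenium ion) | c1cncc(CCCCCCCCCCCCCN2[O+]=C(CCCCCCCCc3cccnc3)[C@H]3CCC[C@H]32)c1 | intermediate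
25 | pyrinodemin B, (3S,3aS,6aR)-3-[8-(pyridin-3-yl)octyl]-1-[13-(pyridin-3-yl)tridecyl]hexahydro-1H-cyclopenta[c][1,2]oxazole | c1cncc(CCCCCCCCCCCCCN2O[C@@H](CCCCCCCCc3cccnc3)[C@H]3CCC[C@H]32)c1 | target

**Step count and risks**

Total step count: 13. Longest linear sequence: 10 steps (steps 1, 2, 3, 4, 5, 7, 10, 11, 12, 13, from 1 to 25).

Steps most likely to fail:

Step 4. The enol formed from the ketene and methanol may be protonated with poor facial selectivity, so that the trans ester predominates. The fallback sets out from 5 and comes back at 7. Irradiation as in step 4 would then give mainly methyl (1R,2R)-2-[(tert-butoxycarbonyl)amino]cyclopentane-1-carboxylate F1. Its dianion (LiN(i-Pr)2, 2.2 equiv, THF, −78 °C) would be selenenylated with PhSeBr to methyl (2R)-2-[(tert-butoxycarbonyl)amino]-1-(phenylselanyl)cyclopentane-1-carboxylate F2. Oxidation with H2O2 (CH2Cl2, 0 °C) and syn-elimination of the selenoxide away from the nitrogen-bearing carbon should give methyl (5R)-5-[(tert-butoxycarbonyl)amino]cyclopent-1-ene-1-carboxylate F3. Hydrogenation over Pd/C in EtOAc, with H2 adding to the face opposite the allylic carbamate, should then set C3a cis to nitrogen and deliver 7. C6a is not touched in this detour.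

Step 7. Formation of the organomagnesium reagent may be undermined by intermolecular N-alkylation of the pyridine by the bromide, Wurtz coupling or electron transfer from Mg to the pyridine ring. The fallback sets out from 8 and comes back at 14, and puts the pyridine on last. Oct-7-en-1-ylmagnesium bromide F4 (from 8-bromooct-1-ene and Mg in THF) would be added to 8 after N-deprotonation with i-PrMgCl, giving tert-butyl N-[(1R,2S)-2-(non-8-enoyl)cyclopentyl]carbamate F5. Hydroboration of the terminal alkene with 9-borabicyclo[3.3.1]nonane (THF, 0 °C to rt), which should outpace ketone reduction, would give tert-butyl N-[(1R,2S)-2-[9-(9-borabicyclo[3.3.1]nonan-9-yl)nonanoyl]cyclopentyl]carbamate F6. B-alkyl Suzuki–Miyaura coupling of F6 with 3-bromopyridine (PdCl2(dppf), K3PO4, DMF–H2O, 50 °C) would then give 14.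

Step 10. While the free β-amino ketone is handled, C3a may epimerise, the amine may be lost by β-elimination, or the iminium ion may be trapped by the ketone enol in an intramolecular Mannich reaction. The fallback sets out from 8 and comes back at 20, and moves the amination ahead of ketone formation. Boc cleavage of 8 (TFA, CH2Cl2) would give (1S,2R)-2-amino-N-methoxy-N-methylcyclopentane-1-carboxamide F7, which is not isolated. Reductive amination of F7 with 18 (Et3N, NaBH(OAc)3, ClCH2CH2Cl) would give (1S,2R)-N-methoxy-N-methyl-2-{[13-(pyridin-3-yl)tridecyl]amino}cyclopentane-1-carboxamide F8, which is far less prone to enolisation and β-elimination than the ketone. Addition of excess 13 (3 equiv, THF, 0 °C to rt) to F8 would then give 20.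

**Further compounds**

F1 | step 4 | methyl (1R,2R)-2-[(tert-butoxycarbonyl)amino]cyclopentane-1-carboxylate | COC(=O)[C@@H]1CCC[C@H]1NC(=O)OC(C)(C)C
F2 | step 4 | methyl (2R)-2-[(tert-butoxycarbonyl)amino]-1-(phenylselanyl)cyclopentane-1-carboxylate (C1 epimers) | COC(=O)C1([Se]c2ccccc2)CCC[C@H]1NC(=O)OC(C)(C)C
F3 | step 4 | methyl (5R)-5-[(tert-butoxycarbonyl)amino]cyclopent-1-ene-1-carboxylate | COC(=O)C1=CCC[C@H]1NC(=O)OC(C)(C)C
F4 | step 7 | oct-7-en-1-ylmagnesium bromide | C=CCCCCCC[Mg]Br
F5 | step 7 | tert-butyl N-[(1R,2S)-2-(non-8-enoyl)cyclopentyl]carbamate | C=CCCCCCCC(=O)[C@H]1CCC[C@H]1NC(=O)OC(C)(C)C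
F6 | step 7 | tert-butyl N-[(1R,2S)-2-[9-(9-borabicyclo[3.3.1]nonan-9-yl)nonanoyl]cyclopentyl]carbamate | O=C(CCCCCCCCB1C2CCCC1CCC2)[C@H]1CCC[C@H]1NC(=O)OC(C)(C)C
F7 | step 10 | (1S,2R)-2-amino-N-methoxy-N-methylcyclopentane-1-carboxamide | CON(C)C(=O)[C@H]1CCC[C@H]1N
F8 | step 10 | (1S,2R)-N-methoxy-N-methyl-2-{[13-(pyridin-3-yl)tridecyl]amino}cyclopentane-1-carboxamide | CON(C)C(=O)[C@H]1CCC[C@H]1NCCCCCCCCCCCCCc1cccnc1
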